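The readings are calculated for an exercise; noise was put on by code.

Bracket the peak of achiral form between two bounds, then ask how much the reagent can have done by that time.

| setting | dusk | autumn | flask |
|---|---|---|---|
| left-handed substrate | 0.20 M | 0.20 M | 0.20 M |
| right-handed substrate | 0.20 M | 0.20 M | 0.20 M |
| reagent | 0.44 M (fed, over 30 h) | 0.29 M (fed, over 30 h) | 0.440 M (fed, over 30 h) |
| remark | the very flask that is asked about, followed so far; the fed solution adds 0.10 times the starting volume | run made earlier; the fed solution adds 0.10 times the starting volume | the fed solution adds 0.10 times the starting volume |
| time |  |  | 15 d |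

- dusk (time / d: achiral form / %, left-handed product / %, left-handed substrate / %): 0.167: 16.1, 1.3, 40.6; 0.417: 22.9, 3.8, 32.1; 0.833: 22.0, 9.6, 22.7; 1.25: 16.7, 15.9, 14.8; 1.67: 12.3, 20.7, 10.7; 2.00: 9.2, 23.6, 8.5; 2.50: 6.5, 26.4, 5.7
- autumn (time / d: achiral form / %, left-handed product / %, left-handed substrate / %): 2.00: 11.5, 17.4, 11.6; 4.00: 3.4, 22.8, 4.3; 6.00: 1.4, 25.8, 1.3; 8.00: 0.3, 25.6, 1.0; 10.0: 0.1, 26.3, 0; 12.0: 0.2, 26.0, 0; 15.0: 0, 25.8, 0.5

(readings scatter by 0.3 percentage points)

- reagent is single-handed; left-handed substrate and right-handed substrate are mirror images of each other, charged as a racemate, each of them at the stated concentration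
- charges are per starting volume, the dose included; the dosed solution carries all of it
- on the list of suspects stand: left-handed substrate <-> achiral form; reagent + left-handed substrate -> left-handed product; achiral form -> waste; reagent -> decomposition product; reagent + right-handed substrate -> right-handed product; reagent <-> dormant form; right-handed substrate <-> achiral form
- the handed part of reagent does not stay in what it makes, so the products of the two hands are mirror images too

- when, up to 15 d, the flask holds most achiral form
- the amount of achiral form, in percent of the left-handed substrate and right-handed substrate together charged, at that time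
- the first time at which achiral form reaches 16%, in the same percent, in d

The flask is the dusk run, so its readings are yours. The floor is the highest reading, 22.9% at 0.417 d. For the ceiling, extend the chord through the first two readings and the chord through those at 0.833 d and 1.25 d, since a curve bending one way stays under both:

rise 0.272 /d, fall 0.127 /d (shares of the charge per day)

crossing at 0.527 d, height 25.9%

The top is round, so take the middle of floor and corner as a tighter ceiling, an estimate and no longer a bound: 24.4%. The first reading stands 0.1 percentage points above the asked level, less than the scatter, so the crossing lies at about 0.167 d.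

Now take the reagent exposure (the time integral of concentration), here the charge fed so far summed over time: c(reagent) × t × t / (2 tf) during the feed, c(reagent) × (t − tf/2) after it. At 2.00 d the dusk run reads 9.2% and the autumn run 11.5%, so the price of exposure is

κ = 0.112 /M/d, of the charge lost as achiral form per unit of exposure.

At 0.527 d the flask has 0.0489 M·d, which costs 0.55 points.

The forecast puts the peak at 23.4% at 0.53 d, inside the bracket, and the level first reached at 0.165 d: “Combining the rise and the sinking plateau places the maximum near 0.5 d”.

The simulation gives 23.5% at 0.526 d, and the level is first reached at 0.171 d.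

    left-handed substrate ⇌ achiral form (K = 1.10, k = 1.63 × 10⁻⁵ /s)
    reagent + left-handed substrate → left-handed product (k = 6.49 × 10⁻⁵ /M/s)
    achiral form → waste (k = 1.17 × 10⁻⁵ /s)
    reagent → decomposition product (k = 4.63 × 10⁻⁸ /s)
    reagent + right-handed substrate → right-handed product (k = 3.32 × 10⁻⁵ /M/s)
    reagent ⇌ dormant form (K = 0.860, k = 1.02 × 10⁻⁴ /s)
    right-handed substrate ⇌ achiral form (K = 1.10, k = 1.63 × 10⁻⁵ /s)

The peak of the flask stands inside your bracket. At 0.526 d its exposure is 0.0487 M·d, which κ prices at 0.55 points. The largest single effect on when the peak comes is the conversion of achiral form into waste: the same run without that step peaks at 0.743 d against 0.526 d. With 0.11 M of reagent, the neighbour's exposure at that time shrinks with its charge, so κ adds 0.41 points and gives 23.9%. Its computed peak is 24.5%.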